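**Remarks on the chemistry.** C4 of the target is R (CIP order C4a > C1 of the 4-aryl group > C3 > H). Coumarin numbering is used throughout, with Cα/Cβ for the ethenyl carbons (Cα on C5). Checked atom by atom, the protected coumarin, the boronic acid and the coupled product are mutually consistent and need no structural correction. The CuH reduction is assumed to run on to the lactol, because the first-formed dihydrocoumarin is an aryl ester, so a re-oxidation is planned.

## Structural features

The target 17 is a 3,4-dihydrocoumarin: benzene ring A is fused to a six-membered lactone through O1–C8a and C4–C4a. Ring A is 1,2,3,5-tetrasubstituted, with O1 on C8a, C4 on C4a, an (E)-2-arylethenyl group on C5 and a free hydroxyl on C7. C4 and Cβ each carry a 4-hydroxy-3-methoxyphenyl (guaiacyl) ring. C4 is the only stereocentre; it is doubly benzylic and β to the lactone carbonyl, so it has no stereochemical neighbour and cannot epimerise by enolisation, but it sits peri to the C5 substituent. The fragile groups are the lactone (an aryl ester, opened by alkoxides, amines, hydride or acidic methanol), the electron-rich E-stilbene (strong acid, light, oxidants, any hydrogenation) and three free phenols. The real difficulty is the peri-crowded C4-aryl/C5-styryl pair on a ring A whose substituents must be placed regiochemically, together with creating C4 in one configuration without reducing the stilbene. The key step exploits the fact that, at the coumarin oxidation level, C4 (of C3=C4) and Cβ (of Cα=Cβ) are both β-termini of alkenes attached to ring A and both carry the same guaiacyl ring, so one arylating agent can serve both.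

## Logic of the disconnections

**17 ⇒ 14.** The three O–CH2 bonds of the methoxymethyl acetals (on O7 and on both guaiacyl oxygens) are cut. The phenols have to be masked through the palladium and copper steps, and a single type of acetal allows one unmasking event. The gain is that every earlier intermediate is non-acidic and not oxidisable. The forward step must cleave three acetals in a non-alcoholic medium that neither opens the lactone nor protonates the stilbene.

**14 ⇒ 16 ⇒ 13.** The C4–H bond (and the C3–H bond formed with it) is removed, which erases the stereocentre and leads back to a planar, achiral coumarin. 16 is interposed because hydride reduction of an aryl-ester lactone is expected to continue to the lactol. The gain is that all skeletal bonds can be made on achiral material. The forward step must deliver hydride to one face of a peri-flanked C4 while leaving the stilbene untouched, and the lactol must then be oxidised without affecting the alkene or the acetals.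

**13 ⇒ 6 + two molecules of 11.** The C4–aryl and Cβ–aryl bonds are cut. Both join the same aryl group to an alkene terminus, so one reagent and one catalyst can form both. Eighteen carbon atoms are removed at once, leaving a 12-carbon achiral bicycle. The forward step needs the aryl group to go to the vinyl terminus and to C4, and both insertions to proceed under one set of conditions despite the peri crowding.

**6 ⇒ 4 + 5.** The C5–Cα bond is cut to an aryl bromide and a vinylboron reagent. The gain is a halocoumarin reachable from a simple phenol. The coupling must leave the lactone closed.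

**4 ⇒ 3 ⇒ 1 + 2.** The O7 acetal is removed, then the C4–C4a and O1–C2 bonds of the pyranone ring, with 2 acting as a three-carbon formylacetic acid equivalent. The gain is two commodity chemicals. The ring closure must occur para to one hydroxyl (ortho to bromine) and not between the two hydroxyls.

**11 ⇒ 8 ⇒ 7.** The C–B bond and then the O–CH2 bond are cut. Halogen–metal exchange must outrun ortho-metalation, and the work-up must spare the acetal.

## Other disconnections considered

**Alternative 1:** The cut is at C5–Cα and C4a–C4.
- Forward step: 2-iodo-3,5-bis(methoxymethoxy)phenyl 4-chlorobenzenesulfonate A1 would give a 3,5-dioxygenated benzyne with i-PrMgCl·LiCl. The (E)-alkenyl Grignard reagent A2 would add to the aryne carbon remote from the neighbouring acetal oxygen, and the resulting aryl-magnesium would be formylated with DMF to give aldehyde A3.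
- In its favour: the substitution pattern of ring A is fixed by the inductive polarisation of the aryne, without the ambiguity of an electrophilic ring closure on a 5-substituted resorcinol. On regiocontrol of ring A this plan is the better one. The E-alkene arrives intact and no aryl group has to be transferred to a peri-crowded planar coumarin.
- Against it here: A3 lacks the lactone, the C4 aryl group and the stereocentre. These would require olefination to an ortho,ortho'-disubstituted cinnamate, an enantioselective conjugate arylation at a very hindered β-carbon, and acetal cleavage with lactonisation. A1 needs desymmetrisation of a triphenol and an iodination that must go between the sulfonate and one acetal, not between the two acetals. Carbometalation of arynes by alkenylmagnesium reagents is less well supported than by aryl or heteroatom nucleophiles, and i-PrMgCl could itself add.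
- Comparison: both key steps form two skeletal bonds. The alternative is polar and needs no oxidant, and its later conjugate arylation would set C4 without a hydride reagent near a stilbene, which is a point in its favour. The chosen plan installs both guaiacyl groups at once and leaves only a reduction; the alternative would need roughly twelve to fourteen steps against nine.

**Alternative 2:** The cut is at C8–C8a and C6–C7, so ring A is built rather than decorated.
- Forward step: heating cyclobutenone A5 with (triisopropylsilyloxy)acetylene A6 would open the four-membered ring to a vinylketene, which adds the ynol ether in a [2+2] sense. A second ring opening and a six-electron electrocyclisation with tautomerisation would give phenol A7, with the free hydroxyl ortho to the side chain and O7 silylated.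
- In its favour: the stereocentre would come from desymmetrisation of a prochiral 3-arylglutaric anhydride to half-ester A4, a dependable reaction run before any sensitive group exists. On security of stereocontrol and on chemoselectivity this plan is the better one. The ring A pattern follows from the pericyclic sequence, O7 and O8a are differentiated automatically, and no peri-hindered coupling is needed.
- Against it here: A5 is unsubstituted at C2, styryl-substituted at C3 and carries a stereogenic side chain at C4. Its short access, a [2+2] cycloaddition of an aldoketene from A4 with a conjugated enyne, belongs to a weak reaction class (aldoketenes dimerise, unactivated alkynes are sluggish). The thermal cascade would expose a styryl-substituted vinylketene and the product stilbene to prolonged heating.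
- Comparison: the mechanism is metal-free and neutral, and the structure is assembled around the crowded positions instead of through them. The hardest compound (A5) lies before the key step, however, where the chosen plan has a three-step core, and the count would be roughly twelve to fourteen steps.

**Alternative 3:** The cut is at C4a–C5.
- Forward step: triketo ester A9 would be saponified in aqueous KOH. The C4a methylene (α to the C8a ketone) would add to the C5 cinnamoyl ketone, and dehydration and enolisation would aromatise ring A to acid A10, which lactonises on acidification. A9 would come from acylation of the dianion of diketone A8 with the activated acid arm of A4.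
- In its favour: the route is metal-free and biomimetic. The stereocentre comes from the same reliable desymmetrisation and is not enolisable, being β to both carbonyl groups. No peri coupling is needed and ring A needs no protecting groups. At about nine to ten steps it is the equal of the chosen plan in step economy and better in security of stereocontrol.
- Against it here: a 1,3,5-triketone has several competing outlets, namely 4-pyranone formation, oxa-Michael addition of an enol oxygen to the cinnamoyl β-carbon, retro-Claisen cleavage in hydroxide, and Claisen closure onto the ester if saponification lags. The required aldol acceptor is the least electrophilic, largely enolised carbonyl, and A9 would be a tautomer mixture that is hard to purify.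
- Comparison: the chosen key step relies on two insertions whose regiochemistry is individually established, whereas this one relies on one folding mode among several. The alternative avoids the reduction near the stilbene but would deliver an oxidation-prone free resorcinol acid.

Key step: step 6

## Route

Step 1
Reactants: 1 5-bromoresorcinol; 2 malic acid
Product: 3 5-bromo-7-hydroxy-2H-chromen-2-one
Conditions: conc. H2SO4, 100–110 °C, 2 h (CO evolved, vented); ice water
Reagents that add atoms: none
Why: Pechmann condensation: in sulfuric acid 2 loses CO and water to give formylacetic acid, which attacks 1 para to one hydroxyl (ortho to bromine) and lactonises onto the adjacent hydroxyl. With no C4 substituent there is no peri strain to divert closure to the position between the two hydroxyls.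

Step 2
Reactants: 3 5-bromo-7-hydroxy-2H-chromen-2-one
Product: 4 5-bromo-7-(methoxymethoxy)-2H-chromen-2-one
Conditions: MOMCl, K2CO3, acetone, 0 °C to rt
Reagents that add atoms: chloromethyl methyl ether, COCCl
Why: O-alkylation of the acidic 7-hydroxyl (Williamson type); the acetal is inert to the base, palladium and hydride steps that follow.

Step 3
Reactants: 4 5-bromo-7-(methoxymethoxy)-2H-chromen-2-one; 5 potassium vinyltrifluoroborate
Product: 6 5-ethenyl-7-(methoxymethoxy)-2H-chromen-2-one
Conditions: PdCl2(dppf)·CH2Cl2 (3 mol %), Et3N, n-PrOH, 90 °C
Reagents that add atoms: none
Why: Suzuki–Miyaura vinylation; the C5–Br bond of the electron-poor coumarin adds readily to zerovalent palladium and the trifluoroborate releases the vinylboron species slowly, which limits Heck oligomerisation. The amine base leaves the lactone closed.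

Step 4
Reactants: 7 4-bromo-2-methoxyphenol
Product: 8 4-bromo-2-methoxy-1-(methoxymethoxy)benzene
Conditions: MOMCl, K2CO3, acetone, rt
Reagents that add atoms: chloromethyl methyl ether, COCCl
Why: Williamson-type acetal formation on the phenol, giving the same protecting group as on the coumarin so that one final operation removes all three.

Step 5
Reactants: 8 4-bromo-2-methoxy-1-(methoxymethoxy)benzene
Product: 11 [3-methoxy-4-(methoxymethoxy)phenyl]boronic acid, via aryllithium 9 (not isolated), via lithium triisopropoxyborate 10 (not isolated)
Conditions: n-BuLi, THF, −78 °C; B(Oi-Pr)3, −78 °C to rt; 1 M HCl to pH 5–6, 0 °C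
Reagents that add atoms: triisopropyl borate, CC(C)OB(OC(C)C)OC(C)C; water, O
Why: Lithiation–borylation: bromine–lithium exchange at −78 °C is faster than ortho-metalation next to the acetal, the borate traps 9 as 10, and brief hydrolysis at pH 5–6 frees the boronic acid without cleaving the acetal.

Step 6
Reactants: 6 5-ethenyl-7-(methoxymethoxy)-2H-chromen-2-one; 11 [3-methoxy-4-(methoxymethoxy)phenyl]boronic acid (4 equiv, in portions)
Product: 13 4-[3-methoxy-4-(methoxymethoxy)phenyl]-5-[(E)-2-[3-methoxy-4-(methoxymethoxy)phenyl]ethenyl]-7-(methoxymethoxy)-2H-chromen-2-one, via mono-arylated 5-styrylcoumarin 12 (not isolated)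
Conditions: Pd(OAc)2 (10 mol %), 1,10-phenanthroline (12 mol %), O2 (1 atm), DMF, 80 °C
Reagents that add atoms: none
Why: Transmetalation of 11 to phenanthroline-ligated divalent palladium gives an aryl–palladium species that inserts the C5 vinyl group syn, with the aryl group on the unsubstituted terminus Cβ and palladium on the benzylic Cα; syn β-hydride elimination releases the (E)-stilbene 12 and O2 returns zerovalent palladium to the divalent state. A second aryl–palladium adds across C3=C4 of 12 with the aryl group at C4, the electrophilic β-carbon of the lactone-conjugated alkene, leaving a palladium enolate at C3; this equilibrates through its oxygen-bound form so that the C4 hydrogen can come syn to the metal, and β-hydride elimination restores the coumarin as 13. The closest known reaction type is the oxidative Heck coupling of arylboronic acids with styrenes and, under this same Pd(OAc)2/1,10-phenanthroline/O2 system, with coumarins at C4; the only addition here is that both alkene classes sit in one substrate and are served in one pot. No ring is closed and no stereocentre is formed; the E geometry follows from syn elimination through the less crowded rotamer. The step needs regioselectivity at both alkenes and no further arylation: the vinyl group is arylated at its terminus for steric reasons and because palladium is better placed at the benzylic carbon, the coumarin at C4 because of polarisation by the carbonyl group, and neither product alkene (an electron-rich 1,2-disubstituted stilbene and a trisubstituted, peri-shielded C3=C4) is a good acceptor for a third aryl group. The vinyl group should react first, so the harder event is insertion at C4 beside the peri styryl group; 11 is therefore used in excess and added in portions to offset homocoupling and oxidation to the phenol. The acetals and the lactone are inert in neutral DMF.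

Step 7
Reactants: 13 4-[3-methoxy-4-(methoxymethoxy)phenyl]-5-[(E)-2-[3-methoxy-4-(methoxymethoxy)phenyl]ethenyl]-7-(methoxymethoxy)-2H-chromen-2-one
Product: 16 (4R)-4-[3-methoxy-4-(methoxymethoxy)phenyl]-5-[(E)-2-[3-methoxy-4-(methoxymethoxy)phenyl]ethenyl]-7-(methoxymethoxy)-3,4-dihydro-2H-chromen-2-ol (C2 epimers), via dihydrocoumarin 14 (not isolated), via silyl acetal 15 (not isolated)
Conditions: Cu(OAc)2·H2O (5 mol %), (R)-DTBM-SEGPHOS (5.5 mol %), HSiMe(OEt)2 (4 equiv), t-BuOH (2 equiv), toluene, 0 °C to rt; aq. NH4F
Reagents that add atoms: none
Why: CuH-catalysed asymmetric conjugate reduction: the bisphosphine-ligated CuH delivers hydride to one face of C4 (ligand control; the R product is expected with the (R)-ligand by analogy with simpler 4-arylcoumarins, to be confirmed, and the (S)-ligand is the remedy if the sense is reversed) and t-BuOH protonates the copper enolate to 14. As an aryl ester, 14 takes a second hydride at C2 and is held as silyl acetal 15, which work-up hydrolyses to 16. The unactivated stilbene should undergo hydrocupration far more slowly than the enoate.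

Step 8
Reactants: 16 (4R)-4-[3-methoxy-4-(methoxymethoxy)phenyl]-5-[(E)-2-[3-methoxy-4-(methoxymethoxy)phenyl]ethenyl]-7-(methoxymethoxy)-3,4-dihydro-2H-chromen-2-ol
Product: 14 (4R)-4-[3-methoxy-4-(methoxymethoxy)phenyl]-5-[(E)-2-[3-methoxy-4-(methoxymethoxy)phenyl]ethenyl]-7-(methoxymethoxy)-3,4-dihydro-2H-chromen-2-one
Conditions: Dess–Martin periodinane (1.3 equiv), CH2Cl2, 0 °C to rt
Reagents that add atoms: none
Why: Dess–Martin oxidation of the cyclic hemiacetal to the lactone, a standard conversion for chroman-2-ols. The near-neutral conditions leave the acetals, the stilbene and C4 (β to the new carbonyl, not enolisable) unchanged and remove the C2 epimer mixture.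

Step 9
Reactants: 14 (4R)-4-[3-methoxy-4-(methoxymethoxy)phenyl]-5-[(E)-2-[3-methoxy-4-(methoxymethoxy)phenyl]ethenyl]-7-(methoxymethoxy)-3,4-dihydro-2H-chromen-2-one
Product: 17 (4R)-7-hydroxy-4-(4-hydroxy-3-methoxyphenyl)-5-[(E)-2-(4-hydroxy-3-methoxyphenyl)ethenyl]-3,4-dihydro-2H-chromen-2-one
Conditions: ZnBr2 (3 equiv), n-PrSH (6 equiv), CH2Cl2, 0 °C to rt, 15 min
Reagents that add atoms: none
Why: Lewis acid-assisted acetal cleavage with thiol capture: ZnBr2 activates each methoxymethyl acetal and the thiol takes the methoxymethyl carbon, freeing the three phenols. The medium is aprotic and alcohol-free, so the lactone is not transesterified, and the electrophilic fragment is trapped by sulfur instead of by the electron-rich rings. C4 is not involved.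

## Compound list

1 | 5-bromoresorcinol (5-bromobenzene-1,3-diol) | Oc1cc(O)cc(Br)c1 | starting material
2 | malic acid (2-hydroxybutanedioic acid, racemic) | OC(CC(=O)O)C(=O)O | starting material
3 | 5-bromo-7-hydroxy-2H-chromen-2-one | O=c1ccc2c(Br)cc(O)cc2o1 | intermediate
4 | 5-bromo-7-(methoxymethoxy)-2H-chromen-2-one | COCOc1cc(Br)c2ccc(=O)oc2c1 | intermediate
5 | potassium vinyltrifluoroborate | [K+].C=C[B-](F)(F)F | starting material
6 | 5-ethenyl-7-(methoxymethoxy)-2H-chromen-2-one | C=Cc1cc(OCOC)cc2oc(=O)ccc12 | intermediate
7 | 4-bromo-2-methoxyphenol | COc1cc(Br)ccc1O | starting material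
8 | 4-bromo-2-methoxy-1-(methoxymethoxy)benzene | COCOc1ccc(Br)cc1OC | intermediate
9 | [3-methoxy-4-(methoxymethoxy)phenyl]lithium | [Li]c1ccc(OCOC)c(OC)c1 | intermediate
10 | lithium [3-methoxy-4-(methoxymethoxy)phenyl]tri(propan-2-yloxy)borate | [Li+].COCOc1ccc([B-](OC(C)C)(OC(C)C)OC(C)C)cc1OC | intermediate
11 | [3-methoxy-4-(methoxymethoxy)phenyl]boronic acid | COCOc1ccc(B(O)O)cc1OC | intermediate
12 | 5-[(E)-2-[3-methoxy-4-(methoxymethoxy)phenyl]ethenyl]-7-(methoxymethoxy)-2H-chromen-2-one | O=c1ccc2c(/C=C/c3ccc(OCOC)c(OC)c3)cc(OCOC)cc2o1 | intermediate
13 | 4-[3-methoxy-4-(methoxymethoxy)phenyl]-5-[(E)-2-[3-methoxy-4-(methoxymethoxy)phenyl]ethenyl]-7-(methoxymethoxy)-2H-chromen-2-one | O=c1cc(-c2ccc(OCOC)c(OC)c2)c2c(/C=C/c3ccc(OCOC)c(OC)c3)cc(OCOC)cc2o1 | intermediate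
14 | (4R)-4-[3-methoxy-4-(methoxymethoxy)phenyl]-5-[(E)-2-[3-methoxy-4-(methoxymethoxy)phenyl]ethenyl]-7-(methoxymethoxy)-3,4-dihydro-2H-chromen-2-one | COCOc1ccc(/C=C/c2cc(OCOC)cc3c2[C@@H](c2ccc(OCOC)c(OC)c2)CC(=O)O3)cc1OC | intermediate
15 | (4R)-2-[diethoxy(methyl)silyl]oxy-4-[3-methoxy-4-(methoxymethoxy)phenyl]-5-[(E)-2-[3-methoxy-4-(methoxymethoxy)phenyl]ethenyl]-7-(methoxymethoxy)-3,4-dihydro-2H-chromene (C2 epimers) | COCOc1ccc(/C=C/c2cc(OCOC)cc3c2[C@@H](c2ccc(OCOC)c(OC)c2)CC(O[Si](C)(OCC)OCC)O3)cc1OC | intermediate
16 | (4R)-4-[3-methoxy-4-(methoxymethoxy)phenyl]-5-[(E)-2-[3-methoxy-4-(methoxymethoxy)phenyl]ethenyl]-7-(methoxymethoxy)-3,4-dihydro-2H-chromen-2-ol (C2 epimers) | COCOc1ccc(/C=C/c2cc(OCOC)cc3c2[C@@H](c2ccc(OCOC)c(OC)c2)CC(O)O3)cc1OC | intermediate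
17 | (4R)-7-hydroxy-4-(4-hydroxy-3-methoxyphenyl)-5-[(E)-2-(4-hydroxy-3-methoxyphenyl)ethenyl]-3,4-dihydro-2H-chromen-2-one | COc1cc(/C=C/c2cc(O)cc3c2[C@@H](c2ccc(O)c(OC)c2)CC(=O)O3)ccc1O | target

## Step count and risks

Total: 9 steps. Longest linear sequence: 7 steps (steps 1, 2, 3, 6, 7, 8, 9); the boronic acid branch is 2 steps (4, 5).

**Step 6 (key step).** The most likely failure is stalling after the first arylation. The C4 insertion must occur beside the peri C5 substituent and leads to a strained planar product, so the palladium enolate may be protonated instead of eliminating (giving racemic dihydrocoumarin), while 11 is consumed by homocoupling and oxidation. The fallback separates the two bond formations and makes the stilbene bond differently. It sets out from 8 and 4. Vinylation of 8 with 5 under the conditions of step 3 would give 2-methoxy-1-(methoxymethoxy)-4-vinylbenzene F1. A Mizoroki–Heck coupling of 4 with F1 (Pd(OAc)2, P(o-tol)3, Et3N, DMF, 100 °C; zerovalent palladium cycle) would form the C5–Cα bond and give 12 as an isolated compound. A single oxidative Heck arylation of 12 with 11, optimised on its own, then comes back to the route at 13. If C4 arylation of 12 itself proved unworkable, the fallback under step 7 would take 12 on to 14.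

**Step 7.** Two processes are the main risks: competing hydrocupration and protonation of the stilbene alkene if the conjugate reduction is slowed by the twisted, peri-flanked 4-aryl group, and erosion of facial selectivity for the same reason; ring-opening over-reduction is a lesser risk. The fallback avoids hydride reagents altogether. It sets out from 6. Arylation of the vinyl group alone at room temperature (Pd(OAc)2, 2,9-dimethyl-1,10-phenanthroline, N-methylmorpholine, MeCN, air, 1.3 equiv of 11) would give 12, isolated. A rhodium-catalysed asymmetric conjugate addition of 11 (Hayashi–Miyaura type; [Rh(acac)(C2H4)2], the SEGPHOS enantiomer that gives the R product, expected to be (R)-SEGPHOS, dioxane/H2O, 60 °C) would then form the C4–aryl bond and the stereocentre together. It comes back to the route at 14, bypassing 13 and 16.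

**Step 1.** Ring closure at the position between the two hydroxyls would give the 7-bromo-5-hydroxy isomer, and sulfonation or charring in hot sulfuric acid is also possible. The fallback sets out from 1. Vilsmeier–Haack formylation (POCl3, DMF, MeCN; then water) should give 2-bromo-4,6-dihydroxybenzaldehyde F2. The isomer question is settled at this stage, since the unwanted 4-bromo-2,6-dihydroxy isomer is symmetric, easily recognised and separable. Wittig olefination with ethyl (triphenylphosphoranylidene)acetate in refluxing N,N-diethylaniline would give ethyl (E)-3-(2-bromo-4,6-dihydroxyphenyl)prop-2-enoate F3, which isomerises and lactonises in the same pot. It comes back to the route at 3.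

**Step 9.** Thiolysis of the aryl-ester lactone, acid-promoted addition or oligomerisation at the electron-rich stilbene, or incomplete cleavage of one of the three acetals are the risks. The fallback accepts ring opening and repairs it. It sets out from 14. HCl in MeOH (rt to 40 °C) would cleave all three acetals, with methanol trapping the formaldehyde equivalent, and would open the lactone to methyl (3R)-3-[2,4-dihydroxy-6-[(E)-2-(4-hydroxy-3-methoxyphenyl)ethenyl]phenyl]-3-(4-hydroxy-3-methoxyphenyl)propanoate F4. Brief warming with catalytic p-TsOH in toluene, with removal of methanol, would re-close the ring. It comes back to the route at 17.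

## Further compounds

F1 | step 6 | 2-methoxy-1-(methoxymethoxy)-4-vinylbenzene | C=Cc1ccc(OCOC)c(OC)c1
F0 | step 7 | none | none
F2 | step 1 | 2-bromo-4,6-dihydroxybenzaldehyde | O=Cc1c(O)cc(O)cc1Br
F3 | step 1 | ethyl (E)-3-(2-bromo-4,6-dihydroxyphenyl)prop-2-enoate | CCOC(=O)/C=C/c1c(O)cc(O)cc1Br
F4 | step 9 | methyl (3R)-3-[2,4-dihydroxy-6-[(E)-2-(4-hydroxy-3-methoxyphenyl)ethenyl]phenyl]-3-(4-hydroxy-3-methoxyphenyl)propanoate | COC(=O)C[C@H](c1ccc(O)c(OC)c1)c1c(O)cc(O)cc1/C=C/c1ccc(O)c(OC)c1
A1 | alternative 1 | 2-iodo-3,5-bis(methoxymethoxy)phenyl 4-chlorobenzenesulfonate | COCOc1cc(OCOC)c(I)c(OS(=O)(=O)c2ccc(Cl)cc2)c1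
A2 | alternative 1 | [(E)-2-[3-methoxy-4-(methoxymethoxy)phenyl]ethenyl]magnesium bromide | COCOc1ccc(/C=C/[Mg]Br)cc1OC
A3 | alternative 1 | 2,4-bis(methoxymethoxy)-6-[(E)-2-[3-methoxy-4-(methoxymethoxy)phenyl]ethenyl]benzaldehyde | O=Cc1c(OCOC)cc(OCOC)cc1/C=C/c1ccc(OCOC)c(OC)c1
A4 | alternative 2 | (3R)-5-methoxy-3-[3-methoxy-4-(methoxymethoxy)phenyl]-5-oxopentanoic acid | COC(=O)C[C@H](c1ccc(OCOC)c(OC)c1)CC(=O)O
A5 | alternative 2 | methyl (3S)-3-[3-methoxy-4-(methoxymethoxy)phenyl]-3-[2-[(E)-2-[3-methoxy-4-(methoxymethoxy)phenyl]ethenyl]-4-oxocyclobut-2-en-1-yl]propanoate (ring stereocentre undefined) | COC(=O)C[C@H](c1ccc(OCOC)c(OC)c1)C1C(=O)C=C1/C=C/c1ccc(OCOC)c(OC)c1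
A6 | alternative 2 | (ethynyloxy)tri(propan-2-yl)silane | C#CO[Si](C(C)C)(C(C)C)C(C)C
A7 | alternative 2 | methyl (3R)-3-[2-hydroxy-6-[(E)-2-[3-methoxy-4-(methoxymethoxy)phenyl]ethenyl]-4-[tri(propan-2-yl)silyl]oxyphenyl]-3-[3-methoxy-4-(methoxymethoxy)phenyl]propanoate | COC(=O)C[C@H](c1ccc(OCOC)c(OC)c1)c1c(O)cc(O[Si](C(C)C)(C(C)C)C(C)C)cc1/C=C/c1ccc(OCOC)c(OC)c1
A8 | alternative 3 | (E)-6-[3-methoxy-4-(methoxymethoxy)phenyl]hex-5-ene-2,4-dione | CC(=O)CC(=O)/C=C/c1ccc(OCOC)c(OC)c1
A9 | alternative 3 | methyl (3R,10E)-3,11-bis[3-methoxy-4-(methoxymethoxy)phenyl]-5,7,9-trioxoundec-10-enoate | COC(=O)C[C@H](c1ccc(OCOC)c(OC)c1)CC(=O)CC(=O)CC(=O)/C=C/c1ccc(OCOC)c(OC)c1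
A10 | alternative 3 | (3R)-3-[2,4-dihydroxy-6-[(E)-2-[3-methoxy-4-(methoxymethoxy)phenyl]ethenyl]phenyl]-3-[3-methoxy-4-(methoxymethoxy)phenyl]propanoic acid | OC(=O)C[C@H](c1ccc(OCOC)c(OC)c1)c1c(O)cc(O)cc1/C=C/c1ccc(OCOC)c(OC)c1
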